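The target is a 2,2-dimethyl-2H-chromene: a pyran ring (O1, C2, C3, C4, C4a, C8a) fused to a resorcinol-type benzene ring. The plan closes that pyran ring at the C4–C4a bond by gold(I)-catalysed 6-endo-dig hydroarylation of an aryl 2-methylbut-3-yn-2-yl ether. The terminal alkyne carbon becomes C4 and is attacked by the arene carbon para to the C7 oxygen, so one operation sets the C–C bond, the ring and the C3=C4 alkene. The precursor is a 5-bromoresorcinol bis-ether (one prenyl, one tertiary propargyl group); its bromine, which ends up at C5, later accepts the 4-hydroxyphenethyl arm by B-alkyl Suzuki coupling.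

Key step: step 3

Remark: the target has no stereocentre (C2 carries two methyl groups) and its ring alkene is cis by constraint, so it is achiral and no enantiocontrol is required.

**Step 1**
Reactants: 1 5-bromobenzene-1,3-diol (5-bromoresorcinol, used in excess), 2 1-bromo-3-methylbut-2-ene (prenyl bromide)
Product: 3 3-bromo-5-[(3-methylbut-2-en-1-yl)oxy]phenol
Conditions: K2CO3 (1 equiv on 2), acetone, rt; excess 1 recovered
Reagents that add atoms: none
Why: Williamson etherification, in which the phenoxide of the symmetric diol displaces bromide from the primary allylic bromide (SN2); the excess of diol biases the statistical outcome toward the mono-ether.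

**Step 2**
Reactants: 3 3-bromo-5-[(3-methylbut-2-en-1-yl)oxy]phenol, 4 3-chloro-3-methylbut-1-yne
Product: 5 1-bromo-3-[(2-methylbut-3-yn-2-yl)oxy]-5-[(3-methylbut-2-en-1-yl)oxy]benzene
Conditions: DBU, CuCl2·2H2O (cat.), MeCN, 0 °C
Reagents that add atoms: none
Why: Copper-catalysed propargylic etherification, in which a copper acetylide ionises the tertiary chloride and the phenoxide captures the resulting electrophile at the tertiary carbon; this is the established way to aryl 1,1-dimethylpropargyl ethers where SN2 is not possible.

**Step 3**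
Reactants: 5 1-bromo-3-[(2-methylbut-3-yn-2-yl)oxy]-5-[(3-methylbut-2-en-1-yl)oxy]benzene
Product: 6 5-bromo-2,2-dimethyl-7-[(3-methylbut-2-en-1-yl)oxy]-2H-chromene
Conditions: JohnPhosAu(MeCN)SbF6 (2 mol%), CH2Cl2, rt
Reagents that add atoms: none
Why: Cationic gold(I) binds the terminal alkyne of 5 as a π-acid, the arene carbon ortho to the propargylic oxygen attacks the terminal alkyne carbon anti to gold (Friedel–Crafts-type C–C bond formation), and rearomatisation followed by protodeauration of the vinyl–gold species at C3 releases chromene 6 and the catalyst. The closest known reaction type is the gold(I)-catalysed intramolecular hydroarylation of aryl propargyl ethers to 2H-chromenes, which is established for 1,1-dimethylpropargyl ethers. The pyran ring closes in the 6-endo-dig mode, which is general for terminal aryl propargyl ethers under gold(I) and is preferred here over 5-exo-dig attack at the internal alkyne carbon. No stereocentre is created, because C2 bears two methyl groups and the new C3=C4 bond is cis by ring constraint. The step needs site selectivity between the two arene carbons ortho to the propargylic oxygen: attack at the carbon para to the prenyloxy group gives an arenium ion stabilised by that oxygen, whereas the other carbon lies between two alkoxy groups, a position that electrophiles avoid in 1-bromo-3,5-dialkoxybenzenes, so the 5-bromo-7-alkoxy isomer should prevail. Chemoselectivity for the alkyne over the prenyl alkene rests on the alkynophilicity of gold(I) at room temperature and low loading, and the aryl bromide is inert.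

**Step 4**
Reactants: 7 4-ethenylphenyl acetate (4-acetoxystyrene), 6 5-bromo-2,2-dimethyl-7-[(3-methylbut-2-en-1-yl)oxy]-2H-chromene
Product: 10 4-{2-[2,2-dimethyl-7-(3-methylbut-2-enyloxy)-2H-chromen-5-yl]ethyl}phenol (the target), via B-[2-(4-acetoxyphenyl)ethyl]-9-BBN 8 (not isolated), via coupled aryl acetate 9 (not isolated)
Conditions: 9-BBN, THF, 0 °C→rt (7 in slight excess over 9-BBN); then 3 M NaOH aq, 6, PdCl2(dppf) (5 mol%), THF, 60 °C; NH4Cl aq work-up
Reagents that add atoms: none
Why: Anti-Markovnikov hydroboration of the styrene with 9-BBN puts boron on the terminal carbon, the B-alkyl Suzuki–Miyaura coupling (oxidative addition into the C5–Br bond, hydroxide-assisted transmetalation, reductive elimination) forms the aryl–CH2 bond without a hydrogenation that the prenyl and chromene alkenes would not survive, and the aqueous hydroxide saponifies the aryl acetate in the same flask.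

**Compound list**
1 | 5-bromobenzene-1,3-diol (5-bromoresorcinol) | Oc1cc(O)cc(Br)c1 | starting material
2 | 1-bromo-3-methylbut-2-ene (prenyl bromide) | CC(C)=CCBr | starting material
3 | 3-bromo-5-[(3-methylbut-2-en-1-yl)oxy]phenol | CC(C)=CCOc1cc(O)cc(Br)c1 | intermediate
4 | 3-chloro-3-methylbut-1-yne | CC(C)(Cl)C#C | starting material
5 | 1-bromo-3-[(2-methylbut-3-yn-2-yl)oxy]-5-[(3-methylbut-2-en-1-yl)oxy]benzene | CC(C)=CCOc1cc(Br)cc(OC(C)(C)C#C)c1 | intermediate
6 | 5-bromo-2,2-dimethyl-7-[(3-methylbut-2-en-1-yl)oxy]-2H-chromene | CC(C)=CCOc1cc(Br)c2c(c1)OC(C)(C)C=C2 | intermediate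
7 | 4-ethenylphenyl acetate (4-acetoxystyrene) | CC(=O)Oc1ccc(C=C)cc1 | starting material
8 | 9-[2-(4-acetoxyphenyl)ethyl]-9-borabicyclo[3.3.1]nonane | CC(=O)Oc1ccc(CCB2C3CCCC2CCC3)cc1 | intermediate
9 | 4-{2-[2,2-dimethyl-7-(3-methylbut-2-enyloxy)-2H-chromen-5-yl]ethyl}phenyl acetate | CC(=O)Oc1ccc(CCc2cc(OCC=C(C)C)cc3OC(C)(C)C=Cc23)cc1 | intermediate
10 | 4-{2-[2,2-dimethyl-7-(3-methylbut-2-enyloxy)-2H-chromen-5-yl]ethyl}phenol | CC(C)=CCOc1cc(CCc2ccc(O)cc2)c2c(c1)OC(C)(C)C=C2 | target

Total step count: 4
Longest linear sequence: 4 steps (1 → 3 → 5 → 6 → 10)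

**Steps most likely to fail**

Step 3 (key step). The risk is C–C bond formation at the arene carbon between the two ether oxygens instead of the one next to bromine, together with gold-induced ionisation or migration of the prenyl ether. The fallback replaces π-acid catalysis by a metal-free pericyclic cascade in which the C4–C4a bond arises in a sigmatropic shift and the ring is closed at O1–C2. Setting out from compound 5, heating in xylene at about 140 °C should trigger the aromatic propargyl Claisen rearrangement to racemic 5-bromo-6-(3-methylbuta-1,2-dien-1-yl)-3-[(3-methylbut-2-en-1-yl)oxy]cyclohexa-2,4-dien-1-one F1. This should tautomerise to 3-bromo-2-(3-methylbuta-1,2-dien-1-yl)-5-[(3-methylbut-2-en-1-yl)oxy]phenol F2. A 1,5-hydrogen shift should then give the o-quinone methide 5-bromo-6-(3-methylbut-2-en-1-ylidene)-3-[(3-methylbut-2-en-1-yl)oxy]cyclohexa-2,4-dien-1-one F3 (butenylidene chain syn to the carbonyl), whose oxa-6π electrocyclisation comes back to the route at compound 6. In the sigmatropic step a meta halogen directs toward its own side and a meta alkoxy group toward the far side, both of which point to the required carbon. The temperature stays below that at which the aryl prenyl ether itself rearranges.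

Step 4. The risk is palladium-induced loss of the prenyl group through π-allyl formation, and β-hydride elimination from the alkylpalladium intermediate leading to hydrodebromination. The fallback is a copper-catalysed Grignard alkylation without palladium. 4-(2-Bromoethyl)phenol F4 would be silylated (TBSCl, imidazole, DMF) to [4-(2-bromoethyl)phenoxy](tert-butyl)dimethylsilane F5. Setting out from compound 6, magnesium insertion (Mg, LiCl, THF) should give [2,2-dimethyl-7-(3-methylbut-2-enyloxy)-2H-chromen-5-yl]magnesium bromide F6. Alkylation of this Grignard reagent by F5 under Li2CuCl4 catalysis (THF/NMP, 0 °C) should give the tert-butyldimethylsilyl ether of the target F7. TBAF (THF, 0 °C) would then come back to the route at compound 10.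

Step 1. The risk is over-alkylation to the bis-ether and competing C-prenylation of the resorcinol nucleus, which erode the statistical mono-etherification. The fallback desymmetrises by halogen–metal exchange instead. Setting out from compound 2, alkylation of 3,5-dibromophenol F8 (K2CO3, DMF, rt) should give 1,3-dibromo-5-[(3-methylbut-2-en-1-yl)oxy]benzene F9. A single bromine–lithium exchange (n-BuLi, THF, −78 °C) should give {3-bromo-5-[(3-methylbut-2-en-1-yl)oxy]phenyl}lithium F10. Trapping with B(OMe)3 should give dimethyl {3-bromo-5-[(3-methylbut-2-en-1-yl)oxy]phenyl}boronate F11, which is oxidised in the same flask (H2O2, NaOH aq, 0 °C) and comes back to the route at compound 3.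

**Further compounds**
F1 | step 3 | 5-bromo-6-(3-methylbuta-1,2-dien-1-yl)-3-[(3-methylbut-2-en-1-yl)oxy]cyclohexa-2,4-dien-1-one (racemic) | O=C1C=C(OCC=C(C)C)C=C(Br)C1C=C=C(C)C
F2 | step 3 | 3-bromo-2-(3-methylbuta-1,2-dien-1-yl)-5-[(3-methylbut-2-en-1-yl)oxy]phenol | CC(C)=C=Cc1c(O)cc(OCC=C(C)C)cc1Br
F3 | step 3 | 5-bromo-6-(3-methylbut-2-en-1-ylidene)-3-[(3-methylbut-2-en-1-yl)oxy]cyclohexa-2,4-dien-1-one (chain syn to the carbonyl) | CC(C)=C/C=C1\C(=O)C=C(OCC=C(C)C)C=C1Br
F4 | step 4 | 4-(2-bromoethyl)phenol | Oc1ccc(CCBr)cc1
F5 | step 4 | [4-(2-bromoethyl)phenoxy](tert-butyl)dimethylsilane | CC(C)(C)[Si](C)(C)Oc1ccc(CCBr)cc1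
F6 | step 4 | [2,2-dimethyl-7-(3-methylbut-2-enyloxy)-2H-chromen-5-yl]magnesium bromide | CC(C)=CCOc1cc([Mg]Br)c2c(c1)OC(C)(C)C=C2
F7 | step 4 | tert-butyldimethylsilyl ether of the target | CC(C)=CCOc1cc(CCc2ccc(O[Si](C)(C)C(C)(C)C)cc2)c2c(c1)OC(C)(C)C=C2
F8 | step 1 | 3,5-dibromophenol | Oc1cc(Br)cc(Br)c1
F9 | step 1 | 1,3-dibromo-5-[(3-methylbut-2-en-1-yl)oxy]benzene | CC(C)=CCOc1cc(Br)cc(Br)c1
F10 | step 1 | {3-bromo-5-[(3-methylbut-2-en-1-yl)oxy]phenyl}lithium | [Li]c1cc(Br)cc(OCC=C(C)C)c1
F11 | step 1 | dimethyl {3-bromo-5-[(3-methylbut-2-en-1-yl)oxy]phenyl}boronate | COB(OC)c1cc(Br)cc(OCC=C(C)C)c1
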